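Readings and results stem from a simulated flask on assumed constants, and the scatter is random.

The constants of this flask are hidden, so I read two rates from the earlier runs, then follow one substrate molecule through its forks.

| setting | noon | summer | flask |
|---|---|---|---|
| left-handed substrate | 9 mM | 14 mM | 18 mM |
| right-handed substrate | 9 mM | 14 mM | 18 mM |
| partner | 54 mM | 54 mM | 54.0 mM |
| free catalyst | 0.36 mM | 0.36 mM | 0.36 mM |
| impurity | 43 µM | 43 µM | 43 µM |
| remark | run made earlier | run made earlier |  |
| time |  |  | 3.0 h |

| run | time / h | left-handed substrate / % | right-handed substrate / % |
|---|---|---|---|
| noon | 0.667 | 41.3 | 42.8 |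
| noon | 1.33 | 35.6 | 37.1 |
| noon | 2.00 | 31.9 | 32.5 |
| noon | 3.00 | 26.1 | 26.8 |
| noon | 4.00 | 22.7 | 23.8 |
| summer | 0.250 | 45.9 | 47.2 |
| summer | 0.500 | 43.6 | 44.7 |
| summer | 1.00 | 38.6 | 39.8 |
| summer | 2.00 | 32.1 | 33.0 |
| summer | 4.00 | 24.0 | 23.7 |

(standard deviation of a reading: 0.5 percentage points)

- free catalyst is single-handed; left-handed substrate and right-handed substrate are mirror images of each other, charged as a racemate, each of them at the stated concentration
- an excess is below zero if the other one leads

* part of the left-handed substrate and right-handed substrate charged together that has reacted at 3.0 h
* excess of left-handed product over right-handed product in the product at 3.0 h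
* excess of right-handed substrate over left-handed substrate among what is left of the two at 3.0 h

After the first hour the gap between right-handed and left-handed substrate reads flat within its scatter while the reaction goes on, so I take it that the two substrates interconvert, as in a dynamic kinetic resolution. The gap already stands at the first summer reading, so I take that time as its half-life:

g = ln 2 / time = 2.77 h⁻¹

Noon between its readings at 2.00 h and 4.00 h gives the rate per molecule of reacting:

κ = 0.163 h⁻¹

Their ratio is the fork number, the rate of reacting over the rate of closing the gap:

ρ = κ/g = 0.0587

When the gap is steady, coupling opens it as fast as flipping closes it, so the excess in the substrate is ρ times the excess in the product.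

Noon keeps 52.9% of its substrate at 3.00 h and loses 15.7% of its partner. The flask has twice the substrate on the same partner, so I let its partner fall proportionally and scale the exponent:

left = 55.8%

The noon and summer readings from the first hour on give a mean gap of 0.81 percentage points; I carry this gap and ρ over to the flask as estimates, so:

eS = gap/left = 1.46%

eP = eS/ρ = 24.8%

The weak link is g, read from one time. A rough check in the summer run needs no g: while right-handed substrate leads, flips keep the product excess above the ratio of the gap to the reacted part, and at the first summer reading that ratio reads 18.8%, with its scatter.

The forecast, which saw the substrate excess as one that “then plateaus within noise”, stands at 43.5%, 1.9% and 1.4%, its product excess lower than my 24.8%. The flask gives 43.3%, 23.5% and 1.39%.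

    partner + free catalyst + left-handed substrate → free catalyst + left-handed product (k = 20000 M⁻² h⁻¹)
    partner + free catalyst + right-handed substrate → free catalyst + right-handed product (k = 12000 M⁻² h⁻¹)
    left-handed substrate ⇌ right-handed substrate (k = 1.30 h⁻¹)
    free catalyst → spent catalyst A (k = 0.0920 h⁻¹)
    free catalyst + impurity → spent catalyst B (k = 1.20 × 10⁶ M⁻¹ h⁻¹)
    free catalyst ⇌ dormant form (K = 0.560, k = 0.0370 h⁻¹)

In the flask at 1.03 h, left-handed substrate couples at 0.20 of its forward flipping rate, so it couples more slowly than it flips, and the pair relaxes with a half-life of 0.267 h, short against 3.0 h. Taking ρ as the flask's at 3.00 h and scaling it by the amounts of free catalyst and partner, I reckon 0.117 for the neighbour flask with 0.90 mM of free catalyst at 3.00 h, which with its product excess of 21.6% gives 2.53%, and that flask stands at 2.81%.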